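**Assumption:** the target has no stereocentre, and its only C=C outside the arenes is the ring-locked cis alkene of the 2H-chromene. The achiral compound as drawn is therefore the "single enantiomer", and no stereocontrol is needed.

**Retrosynthetic overview**
1. Target benzil ⇐ SeO2 (Riley) oxidation of the benzylic CH2 of the matching 2-hydroxydeoxybenzoin.
2. Deoxybenzoin ⇐ alkaline excision of C-2 from a linear 5-methoxy-pyranoisoflavone. The γ-pyrone is a traceless mask that keeps the later 7-OH out of the methylation.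
3. Pyranoisoflavone ⇐ one flask, two rings: propargyl Claisen/oxa-6π (2,2-dimethylpyran), then DMF-DMA annulation (γ-pyrone) on an aryl 1,1-dimethylpropargyl ether.
4. Ether ⇐ para-O-alkylation of the phloroglucinol deoxybenzoin ⇐ Hoesch acylation of phloroglucinol with 4-methoxyphenylacetonitrile.
5. Ring order: both benzene rings are bought; the dimethylpyran and then the γ-pyrone form in the same operation; the γ-pyrone is opened again before the final oxidation.

**Route**

Step 1
Reactants: 1 phloroglucinol (benzene-1,3,5-triol); 2 4-methoxyphenylacetonitrile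
Product: 4 2-(4-methoxyphenyl)-1-(2,4,6-trihydroxyphenyl)ethan-1-one, via ketiminium chloride 3 (not isolated)
Conditions: HCl (g), ZnCl2 (cat.), Et2O, 0 °C to rt; then H2O, 100 °C
Reagents that add atoms: water, O
Why: Houben–Hoesch acylation, in which the nitrilium ion from 2 and HCl attacks the electron-rich, threefold-symmetric ring of 1 once (the ketiminium salt deactivates it) and water then hydrolyses the ketiminium to the aryl ketone.

Step 2
Reactants: 4 2-(4-methoxyphenyl)-1-(2,4,6-trihydroxyphenyl)ethan-1-one; 5 3-chloro-3-methylbut-1-yne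
Product: 6 1-[2,6-dihydroxy-4-(2-methylbut-3-yn-2-yloxy)phenyl]-2-(4-methoxyphenyl)ethan-1-one
Conditions: K2CO3, KI (cat.), CuI (cat.), acetone, 55 °C
Reagents that add atoms: none
Why: Williamson-type O-alkylation with the tertiary propargylic chloride (Cu/KI-assisted), which goes to the para-OH because it is the most acidic and the two ortho-OH groups are hydrogen-bonded to the ketone, and which thereby fixes the oxygen that becomes the pyran oxygen.

Step 3
Reactants: 6 1-[2,6-dihydroxy-4-(2-methylbut-3-yn-2-yloxy)phenyl]-2-(4-methoxyphenyl)ethan-1-one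
Product: 9 5-hydroxy-7-(4-methoxyphenyl)-2,2-dimethyl-2H,6H-pyrano[3,2-g]chromen-6-one (4'-O-methylalpinumisoflavone), via chromene ketone 7 (not isolated), via enaminone 8 (not isolated)
Conditions: DMF, 135 °C; then Me2NCH(OMe)2, 95 °C; dil. HCl work-up
Reagents that add atoms: N,N-dimethylformamide dimethyl acetal, COC(OC)N(C)C
Why: The aryl propargyl Claisen rearrangement/[1,5]-H shift/oxa-6π electrocyclisation can give only one chromene (both ortho carbons are equivalent and the ring oxygen is the ether oxygen), and the DMF-DMA enaminone then closes the γ-pyrone by addition–elimination, expected mainly at the unhindered 7-OH because the 5-OH is buttressed by the peri C4–H and held in the hydrogen bond to the ketone, which gives the linear isomer.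

Step 4
Reactants: 9 5-hydroxy-7-(4-methoxyphenyl)-2,2-dimethyl-2H,6H-pyrano[3,2-g]chromen-6-one
Product: 10 5-methoxy-7-(4-methoxyphenyl)-2,2-dimethyl-2H,6H-pyrano[3,2-g]chromen-6-one
Conditions: Me2SO4, K2CO3, acetone, reflux
Reagents that add atoms: dimethyl sulfate, COS(=O)(=O)OC
Why: Williamson O-methylation of the only OH left, the chelated 5-OH, under forcing but anhydrous conditions that leave the γ-pyrone closed, while the future 7-OH is protected as the pyrone ring oxygen.

Step 5
Reactants: 10 5-methoxy-7-(4-methoxyphenyl)-2,2-dimethyl-2H,6H-pyrano[3,2-g]chromen-6-one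
Product: 12 1-(7-hydroxy-5-methoxy-2,2-dimethyl-2H-chromen-6-yl)-2-(4-methoxyphenyl)ethan-1-one, via hydroxymethylene ketone 11 (not isolated)
Conditions: KOH, EtOH/H2O, reflux, N2; then aq. HCl
Reagents that add atoms: none
Why: Classical alkaline isoflavone cleavage, in which hydroxide adds to C-2 (oxa-Michael), retro-oxa-Michael opening gives the α-formyl ketone and retro-Claisen deformylation expels formate, freeing the masked phenol and returning the benzyl ketone.

Step 6
Reactants: 12 1-(7-hydroxy-5-methoxy-2,2-dimethyl-2H-chromen-6-yl)-2-(4-methoxyphenyl)ethan-1-one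
Product: 13 1-(7-hydroxy-5-methoxy-2,2-dimethyl-2H-chromen-6-yl)-2-(4-methoxyphenyl)ethane-1,2-dione (target)
Conditions: SeO2, 1,4-dioxane/H2O, 100 °C
Reagents that add atoms: selenium dioxide, O=[Se]=O
Why: Riley oxidation of the enolisable benzylic CH2 next to the ketone to the 1,2-diketone, with the chromene untouched because it has no allylic C–H (C-2 is quaternary).

**Compound list**
1 | phloroglucinol (benzene-1,3,5-triol) | Oc1cc(O)cc(O)c1 | starting material
2 | 4-methoxyphenylacetonitrile | COc1ccc(CC#N)cc1 | starting material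
3 | 2-(4-methoxyphenyl)-1-(2,4,6-trihydroxyphenyl)ethan-1-iminium chloride | COc1ccc(CC(=[NH2+])c2c(O)cc(O)cc2O)cc1.[Cl-] | intermediate
4 | 2-(4-methoxyphenyl)-1-(2,4,6-trihydroxyphenyl)ethan-1-one | COc1ccc(CC(=O)c2c(O)cc(O)cc2O)cc1 | intermediate
5 | 3-chloro-3-methylbut-1-yne | CC(C)(Cl)C#C | starting material
6 | 1-[2,6-dihydroxy-4-(2-methylbut-3-yn-2-yloxy)phenyl]-2-(4-methoxyphenyl)ethan-1-one | COc1ccc(CC(=O)c2c(O)cc(OC(C)(C)C#C)cc2O)cc1 | intermediate
7 | 1-(5,7-dihydroxy-2,2-dimethyl-2H-chromen-6-yl)-2-(4-methoxyphenyl)ethan-1-one | COc1ccc(CC(=O)c2c(O)cc3OC(C)(C)C=Cc3c2O)cc1 | intermediate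
8 | 3-(dimethylamino)-1-(5,7-dihydroxy-2,2-dimethyl-2H-chromen-6-yl)-2-(4-methoxyphenyl)prop-2-en-1-one (C=C geometry not fixed) | COc1ccc(cc1)C(=CN(C)C)C(=O)c1c(O)cc2OC(C)(C)C=Cc2c1O | intermediate
9 | 5-hydroxy-7-(4-methoxyphenyl)-2,2-dimethyl-2H,6H-pyrano[3,2-g]chromen-6-one | COc1ccc(cc1)C1=COc2cc3OC(C)(C)C=Cc3c(O)c2C1=O | intermediate
10 | 5-methoxy-7-(4-methoxyphenyl)-2,2-dimethyl-2H,6H-pyrano[3,2-g]chromen-6-one | COc1ccc(cc1)C1=COc2cc3OC(C)(C)C=Cc3c(OC)c2C1=O | intermediate
11 | 3-hydroxy-1-(7-hydroxy-5-methoxy-2,2-dimethyl-2H-chromen-6-yl)-2-(4-methoxyphenyl)prop-2-en-1-one (enol of the α-formyl ketone, C=C geometry not fixed) | COc1ccc(cc1)C(=CO)C(=O)c1c(O)cc2OC(C)(C)C=Cc2c1OC | intermediate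
12 | 1-(7-hydroxy-5-methoxy-2,2-dimethyl-2H-chromen-6-yl)-2-(4-methoxyphenyl)ethan-1-one | COc1ccc(CC(=O)c2c(O)cc3OC(C)(C)C=Cc3c2OC)cc1 | intermediate
13 | 1-(7-hydroxy-5-methoxy-2,2-dimethyl-2H-chromen-6-yl)-2-(4-methoxyphenyl)ethane-1,2-dione | COc1ccc(C(=O)C(=O)c2c(O)cc3c(c2OC)C=CC(C)(C)O3)cc1 | target

**Totals**
Total step count: 6. Longest linear sequence: 6 steps (1 → 13).

**Three steps most likely to fail, with fallbacks**

Step 3 (most at risk). The chromene part is unambiguous. The open question is which phenol closes the γ-pyrone: closure at the 5-OH would give the angular isomer, and the preference for the 7-OH rests on a steric and hydrogen-bonding argument, not on a direct precedent I can point to. If the closure goes the wrong way or DMF-DMA gives side reactions, the γ-pyrone mask is dropped. Ether 6 is heated alone (DMF, 135 °C) and chromene ketone 7 is isolated. Its less hindered 7-OH is capped with MOMCl/i-Pr2NEt (CH2Cl2, 0 °C) to give 1-[5-hydroxy-7-(methoxymethoxy)-2,2-dimethyl-2H-chromen-6-yl]-2-(4-methoxyphenyl)ethan-1-one F1. The remaining chelated 5-OH is methylated (MeI, K2CO3, DMF, 50 °C) to give 1-[5-methoxy-7-(methoxymethoxy)-2,2-dimethyl-2H-chromen-6-yl]-2-(4-methoxyphenyl)ethan-1-one F2. Mild acid (3 M HCl, MeOH, rt) removes the MOM group and gives 12, where the route is rejoined; steps 4 and 5 fall away.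

Step 2. Etherification with a tertiary propargylic chloride on a triphenolic ketone can be low-yielding (bis-alkylation, C-alkylation, elimination of the chloride). The fallback builds the chromene by C–C bond formation first. Ketone 4 is C-prenylated with 2-methylbut-3-en-2-ol/BF3·OEt2 (dioxane, rt) to give 2-(4-methoxyphenyl)-1-[2,4,6-trihydroxy-3-(3-methylbut-2-en-1-yl)phenyl]ethan-1-one F3, a single mono-prenyl isomer by symmetry. DDQ (benzene, 80 °C) then cyclises it oxidatively; closure onto the non-chelated para-OH is expected by analogy with other chelated prenylphenols and must be confirmed on the product. This gives 7, which is treated with DMF-DMA as in the second half of step 3 to reach 9.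

Step 6. SeO2 may over-oxidise the electron-rich phenolic chromene or give selenium-containing by-products. The fallback oxidises through nitrogen instead. Ketone 12 is nitrosated at the benzylic carbon (isoamyl nitrite, NaOEt, EtOH, 0 °C) to give 2-(hydroxyimino)-1-(7-hydroxy-5-methoxy-2,2-dimethyl-2H-chromen-6-yl)-2-(4-methoxyphenyl)ethan-1-one F4. Hydrolytic deoximation (NaHSO3, aq. EtOH, reflux, then dilute HCl) gives 13.

**Further compounds**
F1 | step 3 | 1-[5-hydroxy-7-(methoxymethoxy)-2,2-dimethyl-2H-chromen-6-yl]-2-(4-methoxyphenyl)ethan-1-one | COCOc1cc2OC(C)(C)C=Cc2c(O)c1C(=O)Cc1ccc(OC)cc1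
F2 | step 3 | 1-[5-methoxy-7-(methoxymethoxy)-2,2-dimethyl-2H-chromen-6-yl]-2-(4-methoxyphenyl)ethan-1-one | COCOc1cc2OC(C)(C)C=Cc2c(OC)c1C(=O)Cc1ccc(OC)cc1
F3 | step 2 | 2-(4-methoxyphenyl)-1-[2,4,6-trihydroxy-3-(3-methylbut-2-en-1-yl)phenyl]ethan-1-one | COc1ccc(CC(=O)c2c(O)cc(O)c(CC=C(C)C)c2O)cc1
F4 | step 6 | 2-(hydroxyimino)-1-(7-hydroxy-5-methoxy-2,2-dimethyl-2H-chromen-6-yl)-2-(4-methoxyphenyl)ethan-1-one (oxime geometry not fixed) | COc1ccc(cc1)C(=NO)C(=O)c1c(O)cc2OC(C)(C)C=Cc2c1OC
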